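You have to pick one flask for 6.0 min, so begin with north-west, which stands at the temperature of the cedar run, 37 °C.

| flask | starting material | free enzyme | temperature | remark | time |
|---|---|---|---|---|---|
| birch | 0.050 M | 10 µM | 17 °C | run made earlier |  |
| cedar | 0.075 M | 10 µM | 37 °C | run made earlier |  |
| alder | 0.10 M | 5 µM | 17 °C | run made earlier |  |
| south | 0.10 M | 10 µM | 52 °C |  | 6.0 min |
| south-east | 0.10 M | 10 µM |  | at 52 °C until 2.0 min, from then on at 22 °C | 6.0 min |
| north-west | 0.10 M | 10 µM | 37 °C |  | 6.0 min |
| south-west | 0.10 M | 10 µM | 22 °C |  | 6.0 min |

| run | time / min | target / % |
|---|---|---|
| birch | 3.00 | 12.9 |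
| birch | 4.00 | 16.5 |
| birch | 6.00 | 21.4 |
| birch | 8.00 | 25.7 |
| birch | 15.0 | 37.8 |
| birch | 25.0 | 46.9 |
| birch | 30.0 | 52.4 |
| cedar | 2.00 | 19.7 |
| cedar | 3.00 | 26.2 |
| cedar | 5.00 | 35.4 |
| cedar | 6.00 | 39.3 |
| cedar | 8.00 | 42.6 |
| cedar | 10.0 | 44.1 |
| cedar | 12.0 | 46.4 |
| alder | 3.00 | 10.1 |
| alder | 8.00 | 24.8 |
| alder | 15.0 | 39.7 |
| alder | 25.0 | 52.2 |
| alder | 30.0 | 56.4 |

(standard deviation of a reading: 1 percentage point)

* the best flask by amount of target, in percent of the starting material charged; "all alike" if 1.5 percentage points covers them all (south / south-east / north-west / south-west / all alike)
* amount of target at the end, in percent of the starting material charged, south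
* amount of target at the end, in percent of the starting material charged, south-east
* amount of target at the end, in percent of the starting material charged, north-west
* amount of target at the end, in percent of the starting material charged, south-west

Alder has half the free enzyme of birch and twice the starting material, and at 3.00 min alder read 10.1% against 12.9% for birch. I assume that the early rate, as a fraction of the charge, goes in proportion to c(free enzyme); this pair then makes it go as c(starting material) to the power 0.647, a reading from 17 °C that carries the scatter.

Cedar gained 0.0985 /min of its charge per minute at first, and its last reading, 46.4%, I take as its ceiling. Dividing that ceiling by the early rate gives the fade time, the time constant of the approach to the ceiling: 4.71 min, a reading that carries the scatter.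

I carry this time unchanged to north-west, which has the same temperature and free enzyme as cedar. North-west has more starting material, so with that power its early rate is 0.119 /min and its ceiling 55.9%. After 6.0 min that gives 40.3% for north-west. I reckon no other flask this way, since the runs give no fade time at their temperatures.

The forecast names north-west, with 21% for south, 22% for south-east, 45% for north-west and 37% for south-west. Its ground is its own: “Cedar plateaus, which points to enzyme death”.

The flasks give 28.2% for south, 29.2% for south-east, 43.7% for north-west and 37.2% for south-west, so north-west is the best, as forecast. South and south-east came out higher than forecast.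

    free enzyme → unfolded enzyme (k = 0.00200 /min, Ea = 212 kJ/mol)
    starting material + free enzyme → target + free enzyme, rate k2*[starting material]^3*[free enzyme]/(1 + ([starting material]/Kh2)^3) (0.0710 M, k = 81000 /M³/s, Ea = 23.0 kJ/mol)
    starting material → uncatalysed product (k = 0.0360 /min, Ea = 102 kJ/mol)
    (constants at 37 °C)

North-west gave 43.7% against my 40.3%. At 6.00 min north-west still held 98.8% of its free enzyme and 42.3% of its starting material. Now use the fade time once more, on north-west left longer: at 25 min the same ceiling and fade time give 55.6%, and north-west left until then stood at 57.2%.

The numbers in the tables are simulated with constants of no real substance; scatter was added.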